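**Retrosynthetic overview**
1. Target 29 ⇐ allylic CH3→CHO oxidation of the C2 isopropenyl group of angelate 27 ⇐ angeloylation of hydroxy lactone 24.
2. cis-Lactone of 24 ⇐ 3-OH-directed reduction of a C5 ketone, then oxidative lactonisation of a 2-(hydroxymethyl)vinyl group on C4; C2–H/C3–OH ⇐ formate hydrogenolysis of a dienyl epoxide (ketone → diene → directed epoxidation).
3. Quaternary C1 (CH3, vinyl) and C6–OH ⇐ key step: semipinacol 1,2-vinyl shift of an epoxy tertiary carbinol made in the same flask from α,β-epoxy ketone 6 and vinylmagnesium bromide.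
4. 6 ⇐ "4,4-dimethoxycarvone" 5 ⇐ rhodium-catalysed enantioselective conjugate isopropenylation of quinone monoacetal 3 from o-cresol.
5. Ring order: the carbocycle is the dearomatised o-cresol ring throughout; the γ-lactone (step 13) is the only ring closed later.

Assumption: (R)-2-methylbutanoic acid (single enantiomer, as the target SMILES requires) and angelic acid are bought.
Convention: ring locants C1–C6 are those of the cyclohexane in 29 (C1 = C(CH3)(vinyl), C2 = CH bearing the propenal, C3 = CH–O-angeloyl, C4 = CH bearing the lactone α-carbon, C5 = CH–O of the lactone, C6 = CH–O-2-methylbutanoyl); with the ring drawn C1→C6 clockwise, β is the face toward the viewer (29 is 1β-vinyl, 1α-CH3, 2α, 3α-O, 4β, 5β-O, 6α-O).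

Step 1
Reactants: 1 2-methylphenol
Product: 3 4,4-dimethoxy-2-methylcyclohexa-2,5-dien-1-one, via 4-methoxy-2-methylphenol 2 (not isolated)
Conditions: PhI(OAc)2 (2.2 equiv), MeOH, 0 °C → rt
Reagents that add atoms: methanol, CO
Why: Double oxidative dearomatisation by the trivalent-iodine reagent (phenol → p-methoxyphenol → p-quinone monoacetal) puts the acetal para to the original OH and keeps the 2-methyl enone; no stereocentre.

Step 2
Reactants: 3 4,4-dimethoxy-2-methylcyclohexa-2,5-dien-1-one; 4 potassium trifluoro(prop-1-en-2-yl)borate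
Product: 5 (5S)-4,4-dimethoxy-2-methyl-5-(prop-1-en-2-yl)cyclohex-2-en-1-one
Conditions: [Rh(cod)2]BF4 (3 mol %), (S)-BINAP (3.3 mol %), Et3N, toluene/H2O, rt
Reagents that add atoms: none
Why: Hayashi–Miyaura rhodium-catalysed asymmetric conjugate addition; the alkenyl–rhodium should insert only the unsubstituted enone C=C (the α-methyl enone is much slower) and (S)-BINAP sets C4 (4β, S), the sense taken by analogy with 2-cyclohexenone (the ligand antipode is used if the opposite sense is found).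

Step 3
Reactants: 5 (5S)-4,4-dimethoxy-2-methyl-5-(prop-1-en-2-yl)cyclohex-2-en-1-one
Product: 6 1α,6α-epoxy-5,5-dimethoxy-1-methyl-4β-(prop-1-en-2-yl)cyclohexan-2-one
Conditions: 30% H2O2, NaOH (0.2 equiv), MeOH, 0 °C
Reagents that add atoms: hydrogen peroxide, OO
Why: Weitz–Scheffer nucleophilic epoxidation of a carvone-like enone; hydroperoxide adds axially to C6 anti to the 4β-isopropenyl group (as with carvone), giving the 1α,6α-oxirane.

Step 4
Reactants: 6 1α,6α-epoxy-5,5-dimethoxy-1-methyl-4β-(prop-1-en-2-yl)cyclohexan-2-one; 7 vinylmagnesium bromide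
Product: 9 1β-ethenyl-6α-hydroxy-5,5-dimethoxy-1α-methyl-4β-(prop-1-en-2-yl)cyclohexan-2-one, via epoxy carbinol alkoxide 8 (not isolated)
Conditions: 7 (1.3 equiv), ZnCl2 (10 mol %), THF, −78 → −20 °C; then ZnBr2 (1.5 equiv), CH2Cl2, −20 → 20 °C; H2O
Reagents that add atoms: none
Why: Proposed new method: a one-flask vinylation/zinc-relay semipinacol, in which the triorganozincate from the Grignard reagent and catalytic ZnCl2 adds vinyl to the C2 ketone anti to the oxirane (2β-vinyl, 2α-alkoxide), added ZnBr2 turns the magnesium alkoxide into a bromozinc alkoxide chelated to the oxirane oxygen, the tertiary C1–O bond (remote from the acetal) ionises and the antiperiplanar vinyl group shifts C2→C1 with inversion at C1, setting 1β-vinyl/1α-CH3 and the 6α-carbinol; the closest known reaction type is the stepwise ZnBr2- or BF3-promoted semipinacol rearrangement of isolated 2,3-epoxy alcohols (Suzuki–Tsuchihashi type), which to my knowledge has not been run as an addition–rearrangement relay on an α,β-epoxy ketone.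

Step 5
Reactants: 9 1β-ethenyl-6α-hydroxy-5,5-dimethoxy-1α-methyl-4β-(prop-1-en-2-yl)cyclohexan-2-one
Product: 10 1β-ethenyl-6α-hydroxy-4β-(3-hydroxyprop-1-en-2-yl)-5,5-dimethoxy-1α-methylcyclohexan-2-one
Conditions: SeO2 (0.3 equiv), t-BuOOH (2 equiv), CH2Cl2, 0 °C → rt
Reagents that add atoms: tert-butyl hydroperoxide, CC(C)(C)OO (oxygen passed on by selenium dioxide, O=[Se]=O)
Why: Sharpless-type SeO2/t-BuOOH allylic hydroxylation (ene reaction then 2,3-shift) reaches only the isopropenyl CH3, because the vinyl group has no allylic hydrogen and CH3 reacts before the ring methine; no new stereocentre.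

Step 6
Reactants: 10 1β-ethenyl-6α-hydroxy-4β-(3-hydroxyprop-1-en-2-yl)-5,5-dimethoxy-1α-methylcyclohexan-2-one
Product: 11 4β-[3-(tert-butyldimethylsilyloxy)prop-1-en-2-yl]-1β-ethenyl-6α-hydroxy-5,5-dimethoxy-1α-methylcyclohexan-2-one
Conditions: TBSCl (1.1 equiv), imidazole, CH2Cl2, 0 °C
Reagents that add atoms: tert-butyldimethylsilyl chloride, CC(C)(C)[Si](C)(C)Cl
Why: Silylation selects the primary allylic alcohol over the doubly neopentyl 6α-OH and masks the allylic alcohol so that it cannot steer the vanadium epoxidation of step 8.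

Step 7
Reactants: 11 4β-[3-(tert-butyldimethylsilyloxy)prop-1-en-2-yl]-1β-ethenyl-6α-hydroxy-5,5-dimethoxy-1α-methylcyclohexan-2-one; 12 2-bromopropene
Product: 14 4β-[3-(tert-butyldimethylsilyloxy)prop-1-en-2-yl]-1β-ethenyl-5,5-dimethoxy-1α-methyl-2-(prop-1-en-2-yl)cyclohex-2-en-6α-ol, via tosylhydrazone 13 (not isolated)
Conditions: TsNHNH2, 4 Å MS, 1,4-dioxane, 70 °C; then Pd2(dba)3 (2.5 mol %), XPhos (10 mol %), LiOtBu (3 equiv), 12 (2 equiv), 100 °C, sealed tube
Reagents that add atoms: p-toluenesulfonyl hydrazide, Cc1ccc(cc1)S(=O)(=O)NN (atoms held only in 13)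
Why: Barluenga cross-coupling, in which the tosylhydrazone gives a diazo compound and a palladium carbene, isopropenyl migrates to the carbene carbon and β-hydride elimination can only go toward C3 (C1 is quaternary), giving the 2-isopropenyl C2=C3 diene; no stereocentre.

Step 8
Reactants: 14 4β-[3-(tert-butyldimethylsilyloxy)prop-1-en-2-yl]-1β-ethenyl-5,5-dimethoxy-1α-methyl-2-(prop-1-en-2-yl)cyclohex-2-en-6α-ol
Product: 15 2α,3α-epoxide of 14
Conditions: VO(acac)2 (5 mol %), t-BuOOH (1.5 equiv), toluene, 0 °C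
Reagents that add atoms: tert-butyl hydroperoxide, CC(C)(C)OO
Why: Vanadium-catalysed hydroxyl-directed epoxidation; the homoallylic 6α-OH (a cyclohex-3-en-1-ol array) delivers the peroxide to the α-face of the electron-rich ring C2=C3 bond, while the silyl allyl ether, the vinyl group and the diene terminus are left alone.

Step 9
Reactants: 15 2α,3α-epoxide of 14; 16 (R)-2-methylbutanoic acid
Product: 18 6α-O-[(R)-2-methylbutanoyl] ester of 15, via 2-methylbutanoic 2,4,6-trichlorobenzoic anhydride 17 (not isolated)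
Conditions: 16, 2,4,6-trichlorobenzoyl chloride, Et3N, THF, rt; then 15, DMAP, toluene, 50 °C
Reagents that add atoms: 2,4,6-trichlorobenzoyl chloride, O=C(Cl)c1c(Cl)cc(Cl)cc1Cl (atoms held only in 17)
Why: Yamaguchi esterification of the only free hydroxyl (the hindered 6α-OH) through the mixed anhydride; the α-centre of the acid is not enolised, so (R) is kept.

Step 10
Reactants: 18 6α-O-[(R)-2-methylbutanoyl] ester of 15
Product: 19 3α-hydroxy-2α-(prop-1-en-2-yl) 5,5-dimethyl acetal 6α-ester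
Conditions: Pd2(dba)3·CHCl3 (5 mol %), PBu3 (10 mol %), HCO2H, Et3N, 1,4-dioxane, rt
Reagents that add atoms: none
Why: Tsuji–Shimizu hydrogenolysis of an alkenyl oxirane, in which zerovalent palladium opens the allylic C2–O bond with inversion and the formate-derived hydride goes from the metal (β) face to C2, the more substituted allyl terminus, giving 2β-H (2α-isopropenyl) and the 3α-OH.

Step 11
Reactants: 19 3α-hydroxy-2α-(prop-1-en-2-yl) 5,5-dimethyl acetal 6α-ester
Product: 20 3α-hydroxy-4β-(3-hydroxyprop-1-en-2-yl)-5-oxo 6α-ester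
Conditions: 2 M aq. HCl/THF (1:4), 0 °C → rt
Reagents that add atoms: water, O
Why: Acid hydrolysis of the dimethyl acetal and of the primary silyl ether in one operation; the ester, the alkenes and the β-hydroxy ketone tolerate dilute HCl at this temperature.

Step 12
Reactants: 20 3α-hydroxy-4β-(3-hydroxyprop-1-en-2-yl)-5-oxo 6α-ester
Product: 21 3α,5β-dihydroxy-4β-(3-hydroxyprop-1-en-2-yl) 6α-ester
Conditions: Me4NBH(OAc)3 (5 equiv), AcOH/MeCN (1:1), −25 °C
Reagents that add atoms: none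
Why: Evans–Saksena hydroxyl-directed reduction, in which the axial 3α-OH binds the triacetoxyborohydride and delivers hydride to the α-face of the C5 ketone, giving the anti-1,3-diol (5β-OH).

Step 13
Reactants: 21 3α,5β-dihydroxy-4β-(3-hydroxyprop-1-en-2-yl) 6α-ester
Product: 24 3α-hydroxy cis-fused α-methylene-γ-butyrolactone 6α-ester, via hydroxy enal 22 (not isolated), via lactol 23 (not isolated)
Conditions: activated MnO2 (20 equiv), CH2Cl2, rt
Reagents that add atoms: none
Why: MnO2 oxidises only the primary allylic alcohol; the enal is trapped by the cis 5β-OH as a lactol (the trans-diaxial 3α-OH cannot reach) and the allylic lactol is oxidised on to the cis-fused lactone (oxidative lactonisation).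

Step 14
Reactants: 24 3α-hydroxy cis-fused α-methylene-γ-butyrolactone 6α-ester; 25 angelic acid
Product: 27 3α-O-angeloyl lactone diester, via angelic 2,4,6-trichlorobenzoic anhydride 26 (not isolated)
Conditions: 25, 2,4,6-trichlorobenzoyl chloride, Et3N, toluene, rt; then 24, 80 °C (no DMAP)
Reagents that add atoms: 2,4,6-trichlorobenzoyl chloride, O=C(Cl)c1c(Cl)cc(Cl)cc1Cl (atoms held only in 26)
Why: Yamaguchi-type mixed-anhydride acylation of the only remaining hydroxyl; leaving out DMAP is intended to transfer the angeloyl group without Z→E isomerisation to the tiglate.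

Step 15
Reactants: 27 3α-O-angeloyl lactone diester
Product: 29 target CNP0295282.1, via allylic alcohol 28 (not isolated)
Conditions: SeO2 (0.5 equiv), t-BuOOH (3 equiv), CH2Cl2, rt; then MnO2, rt
Reagents that add atoms: tert-butyl hydroperoxide, CC(C)(C)OO (oxygen passed on by selenium dioxide, O=[Se]=O)
Why: SeO2/t-BuOOH allylic oxidation of the one electron-rich alkene with allylic hydrogens (the C2 isopropenyl group; the lactone methylene and the angelate are electron-poor), finished by MnO2 to the 2-substituted propenal; no stereocentre is touched.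

**Compound list**
1 | 2-methylphenol (o-cresol) | Cc1ccccc1O | starting material
2 | 4-methoxy-2-methylphenol | COc1ccc(O)c(C)c1 | intermediate
3 | 4,4-dimethoxy-2-methylcyclohexa-2,5-dien-1-one | COC1(OC)C=CC(=O)C(C)=C1 | intermediate
4 | potassium trifluoro(prop-1-en-2-yl)borate | CC(=C)[B-](F)(F)F.[K+] | starting material
5 | (5S)-4,4-dimethoxy-2-methyl-5-(prop-1-en-2-yl)cyclohex-2-en-1-one (target locants: C2 ketone, C1=C6, C5 acetal, 4β-isopropenyl) | O=C1C[C@@H](C(C)=C)C(OC)(OC)C=C1C | intermediate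
6 | 1α,6α-epoxy-5,5-dimethoxy-1-methyl-4β-(prop-1-en-2-yl)cyclohexan-2-one (7-oxabicyclo[4.1.0]heptan-2-one, oxirane oxygen trans to isopropenyl) | O=C1C[C@@H](C(C)=C)C(OC)(OC)[C@@H]2O[C@]12C | intermediate
7 | vinylmagnesium bromide | C=C[Mg]Br | starting material
8 | 2β-ethenyl-1α,6α-epoxy-5,5-dimethoxy-1-methyl-4β-(prop-1-en-2-yl)cyclohexan-2α-ol (in the flask as its magnesium/zinc alkoxide; OH cis to the oxirane oxygen) | C=C[C@@]1(O)C[C@@H](C(C)=C)C(OC)(OC)[C@@H]2O[C@]12C | intermediate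
9 | 1β-ethenyl-6α-hydroxy-5,5-dimethoxy-1α-methyl-4β-(prop-1-en-2-yl)cyclohexan-2-one | C=C[C@@]1(C)C(=O)C[C@@H](C(C)=C)C(OC)(OC)[C@@H]1O | intermediate
10 | 1β-ethenyl-6α-hydroxy-4β-(3-hydroxyprop-1-en-2-yl)-5,5-dimethoxy-1α-methylcyclohexan-2-one | C=C[C@@]1(C)C(=O)C[C@@H](C(=C)CO)C(OC)(OC)[C@@H]1O | intermediate
11 | 4β-[3-(tert-butyldimethylsilyloxy)prop-1-en-2-yl]-1β-ethenyl-6α-hydroxy-5,5-dimethoxy-1α-methylcyclohexan-2-one | C=C[C@@]1(C)C(=O)C[C@@H](C(=C)CO[Si](C)(C)C(C)(C)C)C(OC)(OC)[C@@H]1O | intermediate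
12 | 2-bromopropene | CC(Br)=C | starting material
13 | C2 N-tosylhydrazone of 11 | C=C[C@@]1(C)C(=NNS(=O)(=O)c2ccc(C)cc2)C[C@@H](C(=C)CO[Si](C)(C)C(C)(C)C)C(OC)(OC)[C@@H]1O | intermediate
14 | 4β-[3-(tert-butyldimethylsilyloxy)prop-1-en-2-yl]-1β-ethenyl-5,5-dimethoxy-1α-methyl-2-(prop-1-en-2-yl)cyclohex-2-en-6α-ol | C=C[C@@]1(C)C(C(C)=C)=C[C@@H](C(=C)CO[Si](C)(C)C(C)(C)C)C(OC)(OC)[C@@H]1O | intermediate
15 | 2α,3α-epoxide of 14 (2β-isopropenyl, free 6α-OH) | C=C[C@@]1(C)[C@]3(C(C)=C)O[C@@H]3[C@@H](C(=C)CO[Si](C)(C)C(C)(C)C)C(OC)(OC)[C@@H]1O | intermediate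
16 | (R)-2-methylbutanoic acid | CC[C@@H](C)C(=O)O | starting material
17 | (R)-2-methylbutanoic 2,4,6-trichlorobenzoic anhydride | O=C(OC(=O)c1c(Cl)cc(Cl)cc1Cl)[C@H](C)CC | intermediate
18 | 6α-O-[(R)-2-methylbutanoyl] ester of 15 | C=C[C@@]1(C)[C@]3(C(C)=C)O[C@@H]3[C@@H](C(=C)CO[Si](C)(C)C(C)(C)C)C(OC)(OC)[C@@H]1OC(=O)[C@H](C)CC | intermediate
19 | 4β-[3-(tert-butyldimethylsilyloxy)prop-1-en-2-yl]-1β-ethenyl-3α-hydroxy-5,5-dimethoxy-1α-methyl-2α-(prop-1-en-2-yl)cyclohexan-6α-yl (R)-2-methylbutanoate | C=C[C@@]1(C)[C@H](C(C)=C)[C@H](O)[C@@H](C(=C)CO[Si](C)(C)C(C)(C)C)C(OC)(OC)[C@@H]1OC(=O)[C@H](C)CC | intermediate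
20 | 1β-ethenyl-3α-hydroxy-4β-(3-hydroxyprop-1-en-2-yl)-1α-methyl-5-oxo-2α-(prop-1-en-2-yl)cyclohexan-6α-yl (R)-2-methylbutanoate | C=C[C@@]1(C)[C@H](C(C)=C)[C@H](O)[C@@H](C(=C)CO)C(=O)[C@@H]1OC(=O)[C@H](C)CC | intermediate
21 | 1β-ethenyl-3α,5β-dihydroxy-4β-(3-hydroxyprop-1-en-2-yl)-1α-methyl-2α-(prop-1-en-2-yl)cyclohexan-6α-yl (R)-2-methylbutanoate | C=C[C@@]1(C)[C@H](C(C)=C)[C@H](O)[C@@H](C(=C)CO)[C@@H](O)[C@@H]1OC(=O)[C@H](C)CC | intermediate
22 | 4β-(3-oxoprop-1-en-2-yl) analogue of 21 (hydroxy enal) | C=C[C@@]1(C)[C@H](C(C)=C)[C@H](O)[C@@H](C(=C)C=O)[C@@H](O)[C@@H]1OC(=O)[C@H](C)CC | intermediate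
23 | cis-fused lactol from 22 (C5–O closed onto the aldehyde, anomeric centre as a mixture) | C=C[C@@]1(C)[C@H](C(C)=C)[C@H](O)[C@H]2C(=C)C(O)O[C@H]2[C@@H]1OC(=O)[C@H](C)CC | intermediate
24 | cis-fused (4β-C, 5β-O) α-methylene-γ-butyrolactone with 3α-OH, 2α-isopropenyl, 1β-vinyl, 1α-CH3 and 6α-O-(R)-2-methylbutanoyl | C=C[C@@]1(C)[C@H](C(C)=C)[C@H](O)[C@H]2C(=C)C(=O)O[C@H]2[C@@H]1OC(=O)[C@H](C)CC | intermediate
25 | angelic acid, (Z)-2-methylbut-2-enoic acid | C/C=C(/C)C(=O)O | starting material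
26 | (Z)-2-methylbut-2-enoic 2,4,6-trichlorobenzoic anhydride | C/C=C(/C)C(=O)OC(=O)c1c(Cl)cc(Cl)cc1Cl | intermediate
27 | 3α-O-angeloyl ester of 24 (C2 side chain still isopropenyl) | C=C[C@@]1(C)[C@H](C(C)=C)[C@H](OC(=O)/C(C)=C\C)[C@H]2C(=C)C(=O)O[C@H]2[C@@H]1OC(=O)[C@H](C)CC | intermediate
28 | 2α-(3-hydroxyprop-1-en-2-yl) analogue of 27 (allylic alcohol) | C=C[C@@]1(C)[C@H](C(=C)CO)[C@H](OC(=O)/C(C)=C\C)[C@H]2C(=C)C(=O)O[C@H]2[C@@H]1OC(=O)[C@H](C)CC | intermediate
29 | CNP0295282.1: 2α-(3-oxoprop-1-en-2-yl), 3α-O-angeloyl, 6α-O-[(R)-2-methylbutanoyl], 1β-vinyl, 1α-methyl, cis-fused α-methylene-γ-butyrolactone | C=C[C@@]1(C)[C@H](C(=C)C=O)[C@H](OC(=O)/C(C)=C\C)[C@H]2C(=C)C(=O)O[C@H]2[C@@H]1OC(=O)[C@H](C)CC | target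

**Count**
Total steps: 15. Longest linear sequence: 15 (1 → 29); all other reactants are bought.

**Three steps most likely to fail**

Step 2 (site- and enantioselective conjugate addition to an unsymmetrical quinone monoacetal). The fallback sets out from 4 and comes back at 5. It removes the site-selectivity question by using the symmetrical monoacetal 4,4-dimethoxycyclohexa-2,5-dien-1-one F1 (made from phenol with PhI(OAc)2/MeOH as in step 1). The same rhodium/(S)-BINAP addition of 4 gives (5S)-4,4-dimethoxy-5-(prop-1-en-2-yl)cyclohex-2-en-1-one F2. The methyl group is then put in by α-iodination (I2, pyridine, CH2Cl2) to (5S)-2-iodo-4,4-dimethoxy-5-(prop-1-en-2-yl)cyclohex-2-en-1-one F3, followed by Suzuki methylation (MeB(OH)2, Pd(dppf)Cl2, K2CO3, dioxane/H2O) to give 5.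

Step 4 (the proposed one-flask vinylation/semipinacol). The fallback sets out from 6 and comes back at 9, using known chemistry in two separate operations. Vinylmagnesium bromide (with CeCl3) is added at −78 °C, the reaction is quenched and the epoxy alcohol 8 is isolated. The purified 8 is then rearranged by the established ZnBr2-catalysed (or BF3·OEt2, −78 °C) semipinacol 1,2-vinyl shift. This makes no compound outside the list (F0).

Step 7 (Barluenga coupling on a hindered α-quaternary, β-hydroxy ketone). The fallback sets out from 11 and comes back at 14 through an enol triflate. The 6α-OH is capped (TMSCl, imidazole) to give the 6-O-trimethylsilyl ether of 11 F4. KHMDS/PhNTf2 in THF at −78 °C gives the C2 enol triflate F5 (enolisation is only possible toward C3). Suzuki coupling with 4 (Pd(dppf)Cl2, Cs2CO3, THF/H2O, 60 °C) gives the 6-O-trimethylsilyl ether of 14 F6, and K2CO3/MeOH frees 14.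

Further compounds
F1 | step 2 | 4,4-dimethoxycyclohexa-2,5-dien-1-one | COC1(OC)C=CC(=O)C=C1
F2 | step 2 | (5S)-4,4-dimethoxy-5-(prop-1-en-2-yl)cyclohex-2-en-1-one | O=C1C[C@@H](C(C)=C)C(OC)(OC)C=C1
F3 | step 2 | (5S)-2-iodo-4,4-dimethoxy-5-(prop-1-en-2-yl)cyclohex-2-en-1-one | O=C1C[C@@H](C(C)=C)C(OC)(OC)C=C1I
F0 | step 4 | none | none
F4 | step 7 | 6-O-trimethylsilyl ether of 11 | C=C[C@@]1(C)C(=O)C[C@@H](C(=C)CO[Si](C)(C)C(C)(C)C)C(OC)(OC)[C@@H]1O[Si](C)(C)C
F5 | step 7 | C2 enol triflate (C2=C3) of F4 | C=C[C@@]1(C)C(OS(=O)(=O)C(F)(F)F)=C[C@@H](C(=C)CO[Si](C)(C)C(C)(C)C)C(OC)(OC)[C@@H]1O[Si](C)(C)C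
F6 | step 7 | 6-O-trimethylsilyl ether of 14 | C=C[C@@]1(C)C(C(C)=C)=C[C@@H](C(=C)CO[Si](C)(C)C(C)(C)C)C(OC)(OC)[C@@H]1O[Si](C)(C)C
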